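**Retrosynthetic overview**
1. The strategy rests on ring B: it carries oxygen on C6 and on C9, the two carbons that flank the C5–C10 ring fusion. A C6 nitro group (masked ketone) and a C9 silyl enol ether therefore polarise an acyclic triene so that C5–C10 and C6–C7 form in one intramolecular Diels–Alder reaction that closes rings A and B together.
2. Target ⇐ 3β,6β-diol 47 (selective 3-O-acetylation) ⇐ enone acid 45: the γ-lactone (O16–C15) and the spiro tetrahydrofuran (O13–C9, oxa-Michael onto the C8=C9–C7=O enone) close last; C13 is brought in from (S)-malic acid.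
3. Enone 42 ⇐ C9–C11 bond by 1,2-addition of the side-chain organocerium to the C7=C8–C9=O enone 29, then oxidative 1,3-transposition; 29 ⇐ cycloadduct 24 by Nef reaction, α-face reduction at C6 and Saegusa–Ito oxidation.
4. 24 ⇐ nitro triene 23 (key step) ⇐ Henry condensation on aldehyde 20; C3 by CBS reduction; the Z tetrasubstituted enol silane is fixed by making C9=C10 part of enol lactone 11 before that ring is opened.
5. Ring order: rings A and B together (step 13), then the lactone and the tetrahydrofuran (step 27).

Key step: step 13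

Assumption: atoms are numbered as in the labdane skeleton (C1–C10 decalin, C11–C16 side chain, C17 on C8, C20 on C10); TBS = tert-butyldimethylsilyl, TES = triethylsilyl; compounds 4–9 are racemic at the future C10, which is immaterial because C10 becomes sp2 in step 5.

**Route**

Step 1
Reactants: 1 δ-valerolactone; 2 iodomethane
Product: 4 3-methyltetrahydro-2H-pyran-2-one (racemic), via lithium lactone enolate 3 (not isolated)
Conditions: LiN(i-Pr)2, THF, −78 °C; MeI, −78 → −20 °C
Reagents that add atoms: iodomethane (2), CI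
Why: Kinetic lactone enolate alkylation should install the future C20 methyl group α to the carbonyl, the new centre being racemic and erased in step 5.

Step 2
Reactants: 4 3-methyltetrahydro-2H-pyran-2-one; 5 N,O-dimethylhydroxylamine hydrochloride
Product: 6 5-hydroxy-N-methoxy-N,2-dimethylpentanamide (racemic)
Conditions: MeNH(OMe)·HCl, i-PrMgCl, THF, −20 → 0 °C
Reagents that add atoms: N,O-dimethylhydroxylamine hydrochloride (5), Cl.CNOC
Why: Aminolysis of the lactone by the magnesium amide (Weinreb amide formation) should open the ring to an amide that accepts only one organometallic equivalent.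

Step 3
Reactants: 6 5-hydroxy-N-methoxy-N,2-dimethylpentanamide; 7 isopropenylmagnesium bromide
Product: 8 7-hydroxy-2,4-dimethylhept-1-en-3-one (racemic)
Conditions: CH2=C(Me)MgBr (3 eq), THF, 0 °C; aq. NH4Cl
Reagents that add atoms: isopropenylmagnesium bromide (7), CC(=C)[Mg]Br
Why: Grignard addition to the Weinreb amide stops at the chelated tetrahedral adduct, so the isopropenyl ketone (C7–C9 with C17) should form without over-addition, the first equivalent being consumed by the free hydroxyl.

Step 4
Reactants: 8 7-hydroxy-2,4-dimethylhept-1-en-3-one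
Product: 9 4,6-dimethyl-5-oxohept-6-enoic acid (racemic)
Conditions: TEMPO (0.2 eq), PhI(OAc)2 (2.2 eq), MeCN/H2O, rt
Reagents that add atoms: water, O
Why: Oxoammonium (TEMPO) oxidation should take the primary alcohol through the aldehyde hydrate to the acid without touching the enone.

Step 5
Reactants: 9 4,6-dimethyl-5-oxohept-6-enoic acid; 10 acetic anhydride
Product: 11 5-methyl-6-(prop-1-en-2-yl)-3,4-dihydro-2H-pyran-2-one
Conditions: Ac2O, NaOAc (cat.), BHT, 110 °C
Reagents that add atoms: none
Why: Enol lactonisation of the δ-keto acid through its mixed anhydride can only engage the C10 enol (C8 bears no hydrogen), so the six-membered ring should lock O9 cis to C1 across the new C9=C10 bond.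

Step 6
Reactants: 11 5-methyl-6-(prop-1-en-2-yl)-3,4-dihydro-2H-pyran-2-one; 5 N,O-dimethylhydroxylamine hydrochloride
Product: 13 (Z)-5-(tert-butyldimethylsilyloxy)-N-methoxy-N,4,6-trimethylhepta-4,6-dienamide, via chloromagnesium Z-enolate 12 (not isolated)
Conditions: MeNH(OMe)·HCl (1.2 eq), i-PrMgCl (2.4 eq), THF, −20 °C; add 11; then TBSOTf, −78 → 0 °C
Reagents that add atoms: N,O-dimethylhydroxylamine hydrochloride (5), Cl.CNOC; tert-butyldimethylsilyl trifluoromethanesulfonate, CC(C)(C)[Si](C)(C)OS(=O)(=O)C(F)(F)F
Why: Acyl substitution on the enol ester expels the enolate with its ring-defined geometry and O-silylation by the silyl triflate should fix the Z tetrasubstituted enol silane (regio- and stereospecific enolate generation from an enol ester).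

Step 7
Reactants: 13 (Z)-5-(tert-butyldimethylsilyloxy)-N-methoxy-N,4,6-trimethylhepta-4,6-dienamide; 14 isobutyronitrile
Product: 16 (Z)-7-(tert-butyldimethylsilyloxy)-2,2,6,8-tetramethyl-3-oxonona-6,8-dienenitrile, via lithium hemiaminal adduct 15 (not isolated)
Conditions: i-PrCN, LiN(i-Pr)2, THF, −78 °C; then 13, −78 → −40 °C; aq. NH4Cl
Reagents that add atoms: isobutyronitrile (14), CC(C)C#N
Why: Addition of the α-lithiated nitrile to the Weinreb amide gives a chelate that collapses only on quench, so the β-keto nitrile with the C4 gem-dimethyl group should form without enolisation of the new ketone or loss of the enol silane.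

Step 8
Reactants: 16 (Z)-7-(tert-butyldimethylsilyloxy)-2,2,6,8-tetramethyl-3-oxonona-6,8-dienenitrile
Product: 17 (3S,6Z)-7-(tert-butyldimethylsilyloxy)-3-hydroxy-2,2,6,8-tetramethylnona-6,8-dienenitrile
Conditions: (R)-2-methyl-CBS-oxazaborolidine (0.2 eq), catecholborane, toluene, −78 °C
Reagents that add atoms: none
Why: Corey–Bakshi–Shibata reduction distinguishes the tertiary C(Me)2CN flank from the primary alkyl flank, so the (R)-catalyst should deliver hydride to give the (S)-carbinol at C3, and catecholborane at −78 °C leaves the diene untouched.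

Step 9
Reactants: 17 (3S,6Z)-7-(tert-butyldimethylsilyloxy)-3-hydroxy-2,2,6,8-tetramethylnona-6,8-dienenitrile
Product: 18 (3S,6Z)-3,7-bis(tert-butyldimethylsilyloxy)-2,2,6,8-tetramethylnona-6,8-dienenitrile
Conditions: TBSOTf, 2,6-lutidine, CH2Cl2, −78 → 0 °C
Reagents that add atoms: tert-butyldimethylsilyl trifluoromethanesulfonate, CC(C)(C)[Si](C)(C)OS(=O)(=O)C(F)(F)F
Why: Silyl triflate silylation of the hindered neopentyl-type secondary alcohol is a standard protection that the enol silane tolerates.

Step 10
Reactants: 18 (3S,6Z)-3,7-bis(tert-butyldimethylsilyloxy)-2,2,6,8-tetramethylnona-6,8-dienenitrile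
Product: 20 (3S,6Z)-3,7-bis(tert-butyldimethylsilyloxy)-2,2,6,8-tetramethylnona-6,8-dienal, via N-diisobutylalumino imine 19 (not isolated)
Conditions: i-Bu2AlH, toluene, −78 °C; aq. KNaC4H4O6 (potassium sodium tartrate), then SiO2
Reagents that add atoms: water, O
Why: Partial hydride reduction of the nitrile stops at the N-aluminoimine, whose mild hydrolysis should give the non-enolisable neopentyl aldehyde (C5).

Step 11
Reactants: 20 (3S,6Z)-3,7-bis(tert-butyldimethylsilyloxy)-2,2,6,8-tetramethylnona-6,8-dienal; 21 nitromethane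
Product: 22 (4S,7Z)-4,8-bis(tert-butyldimethylsilyloxy)-3,3,7,9-tetramethyl-1-nitrodeca-7,9-dien-2-ol (both C2 epimers)
Conditions: MeNO2 (10 eq), tetramethylguanidine (0.2 eq), THF, 0 °C → rt
Reagents that add atoms: nitromethane (21), C[N+](=O)[O-]
Why: Base-catalysed Henry (nitroaldol) addition to the non-enolisable aldehyde should add C6 with its nitro group, the new carbinol centre being removed in step 12.

Step 12
Reactants: 22 (4S,7Z)-4,8-bis(tert-butyldimethylsilyloxy)-3,3,7,9-tetramethyl-1-nitrodeca-7,9-dien-2-ol
Product: 23 (1E,4S,7Z)-4,8-bis(tert-butyldimethylsilyloxy)-3,3,7,9-tetramethyl-1-nitrodeca-1,7,9-triene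
Conditions: MsCl, Et3N, CH2Cl2, −20 → 0 °C
Reagents that add atoms: none
Why: Mesylation and E1cB elimination of the β-nitro alcohol should give the conjugated E-nitroalkene, which cannot deconjugate because C4 is quaternary.

Step 13
Reactants: 23 (1E,4S,7Z)-4,8-bis(tert-butyldimethylsilyloxy)-3,3,7,9-tetramethyl-1-nitrodeca-1,7,9-triene
Product: 24 trans-fused cycloadduct (3β-OTBS; 5α-H; 6α-NO2; 10β-methyl; 4,4-dimethyl; C8=C9 enol silane with 8-methyl and 9-OTBS)
Conditions: toluene (0.01 M), BHT (cat.), 110 °C, sealed tube, Ar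
Reagents that add atoms: none
Why: Proposed new method: on heating, the electron-rich Z-2-silyloxydiene (C10=C9–C8=C7) and the electron-poor E-nitroalkene (C5=C6) should combine in a normal-demand intramolecular Diels–Alder reaction that forms C5–C10 and C6–C7, either in concert, or by Michael addition of C10 to C5 and collapse of the nitronate onto C7, or through a hetero-[4+2] nitronate and [3,3] shift, all of which end in the same adduct; the closest known reactions are the thermal cyclisations of (E)-1-nitro-1,7,9-decatrienes to trans-decalins and the cycloadditions of 2-silyloxydienes with nitroalkenes, whereas a tetrasubstituted enol silane terminus that becomes a quaternary carbon has not been shown. Ring B closes as the [4+2] cyclohexene and ring A closes through the four-carbon tether C1–C4 as a six-membered ring (6-exo in the stepwise picture). C10 is set by the Z enol geometry (tether outside, methyl inside) together with the diene face that the chair-like tether presents when the C3 silyloxy group is equatorial, so the methyl group ends β and cis to the C3 oxygen. C5 follows from the trans-fused arrangement of tether and diene, and C6 from the endo nitro group and the retained E geometry, giving 5α-H and 6α-NO2. The step needs regioselectivity, which the tether and the matched polarity (nucleophilic C10, electrophilic C5) both enforce, and C10/C3 diastereoselectivity, which rests on the equatorial C3 substituent; a cis-fused by-product with the same C10 configuration would converge after step 14 by epimerisation at C5.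

Step 14
Reactants: 24 trans-fused cycloadduct
Product: 26 C6 ketone (3β-OTBS; 5α-H; C8=C9 enol silane retained), via potassium nitronate 25 (not isolated)
Conditions: KN(SiMe3)2, THF, −78 → 0 °C; MoO5·pyridine·HMPA, −78 → 0 °C
Reagents that add atoms: oxodiperoxomolybdenum pyridine hexamethylphosphoramide complex (MoO5·pyridine·HMPA), O=[Mo]12(OO1)OO2.c1ccncc1.CN(C)P(=O)(N(C)C)N(C)C
Why: Oxidative Nef reaction in which the nitronate is oxygenated at carbon by the peroxomolybdenum reagent and loses nitrite, a reagent that attacks anions but not silyl enol ethers, while C5 can equilibrate α to the new ketone toward the trans fusion.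

Step 15
Reactants: 26 C6 ketone
Product: 27 6β-alcohol (3β-OTBS; 5α-H; 10β-methyl; C8=C9 enol silane)
Conditions: LiAlH4, THF, −40 °C
Reagents that add atoms: none
Why: Hydride reduction of the ketone should occur from the α-face because the β-face is screened by the axial methyl groups on C4 and C10, which gives the axial 6β-hydroxyl.

Step 16
Reactants: 27 6β-alcohol
Product: 28 6β-OTES ether of 27
Conditions: TESOTf, 2,6-lutidine, CH2Cl2, 0 °C → rt
Reagents that add atoms: triethylsilyl trifluoromethanesulfonate, CC[Si](CC)(CC)OS(=O)(=O)C(F)(F)F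
Why: A silyl triflate is used because the axial 6β-hydroxyl flanked by two syn-axial methyl groups is too hindered for silyl chlorides, and the ether protects C6 through the oxidations that follow.

Step 17
Reactants: 28 6β-OTES ether
Product: 29 C7=C8 enone with C9 ketone (3β-OTBS; 6β-OTES; 8-methyl)
Conditions: Pd(OAc)2 (1.1 eq), MeCN, 40 °C
Reagents that add atoms: none
Why: Saegusa–Ito oxidation, in which palladation of the enol silane at C8 and β-hydride elimination toward C7 should give the conjugated endocyclic enone.

Step 18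
Reactants: 30 (S)-malic acid; 31 pivalaldehyde
Product: 32 2-[(2S,4S)-2-tert-butyl-5-oxo-1,3-dioxolan-4-yl]acetic acid
Conditions: t-BuCHO, TsOH (cat.), H2SO4 (cat.), pentane, reflux, Dean–Stark
Reagents that add atoms: pivalaldehyde (31), CC(C)(C)C=O
Why: Acid-catalysed acetalisation of the α-hydroxy acid unit gives the cis-dioxolanone under thermodynamic control, which stores the stereocentre for alkylation (self-regeneration of stereocentres).

Step 19
Reactants: 32 2-[(2S,4S)-2-tert-butyl-5-oxo-1,3-dioxolan-4-yl]acetic acid; 33 1-bromo-3-methylbut-2-ene (prenyl bromide)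
Product: 35 2-[(2S,4S)-2-tert-butyl-4-(3-methylbut-2-enyl)-5-oxo-1,3-dioxolan-4-yl]acetic acid, via dilithium enolate carboxylate 34 (not isolated)
Conditions: LiN(SiMe3)2 (2.2 eq), THF, −78 °C; prenyl bromide, −78 → −20 °C; 1 M HCl
Reagents that add atoms: prenyl bromide (33), CC(C)=CCBr
Why: The ring enolate is alkylated on the face opposite the tert-butyl group, so the prenyl group takes the place of the former hydrogen with retention and sets the fully substituted carbon that becomes C13.

Step 20
Reactants: 35 prenylated dioxolanone acid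
Product: 36 (S)-2-(3-methylbut-2-enyl)butane-1,2,4-triol
Conditions: LiAlH4, THF, 0 °C → reflux
Reagents that add atoms: none
Why: Hydride reduction converts the acid into the C11 carbinol and the dioxolanone carbonyl into the C16 carbinol and releases the acetal carbon as neopentyl alcohol, without touching the stereocentre.

Step 21
Reactants: 36 (S)-2-(3-methylbut-2-enyl)butane-1,2,4-triol
Product: 37 2-[(S)-2,2-dimethyl-4-(3-methylbut-2-enyl)-1,3-dioxolan-4-yl]ethanol
Conditions: Me2C(OMe)2, TsOH (cat.), acetone, rt
Reagents that add atoms: 2,2-dimethoxypropane, COC(C)(C)OC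
Why: Acetonide formation under thermodynamic control selects the five-membered dioxolane on O13/O16, since the six-membered alternative would carry an axial group on a fully substituted carbon, and leaves the primary C11 hydroxyl free.

Step 22
Reactants: 37 acetonide alcohol
Product: 38 (S)-4-(2-iodoethyl)-2,2-dimethyl-4-(3-methylbut-2-enyl)-1,3-dioxolane
Conditions: I2, PPh3, imidazole, CH2Cl2, 0 °C
Reagents that add atoms: iodine, [I][I]
Why: Appel-type iodination converts the primary alcohol into the iodide by SN2 displacement without affecting the alkene or the acetonide.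

Step 23
Reactants: 29 C7=C8 enone with C9 ketone; 38 side-chain iodide
Product: 41 C9 tertiary allylic alcohol bearing the C11–C16 side chain (C7=C8; C9 configuration not assigned), via alkyllithium 39 (not isolated), via alkylcerium dichloride 40 (not isolated)
Conditions: 38, t-BuLi (2 eq), Et2O, −78 °C; CeCl3, THF, −78 °C; then 29, −78 → −40 °C
Reagents that add atoms: none
Why: Iodine–lithium exchange, transmetalation to cerium and 1,2-addition to the hindered enone carbonyl should form C9–C11, the organocerium suppressing enolisation and conjugate addition, carbolithiation of the trisubstituted prenyl alkene not competing at −78 °C, and the configuration of the new carbinol being irrelevant because C9 becomes sp2 in step 24.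

Step 24
Reactants: 41 C9 tertiary allylic alcohol
Product: 42 C8=C9 enone with C7 ketone (3β-OTBS; 6β-OTES; side chain on C9)
Conditions: pyridinium chlorochromate (C5H5NH[CrO3Cl]), 4 Å molecular sieves, CH2Cl2, rt
Reagents that add atoms: pyridinium chlorochromate, [O-][Cr](=O)(=O)Cl.c1cc[nH+]cc1
Why: Babler–Dauben oxidative transposition, in which the chromate ester of the tertiary allylic alcohol undergoes a [3,3] shift to C7 and is oxidised there, should give the C7 ketone conjugated with the tetrasubstituted C8=C9 alkene.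

Step 25
Reactants: 42 C8=C9 enone with C7 ketone
Product: 44 C15 aldehyde (prenyl group cut to CH2CHO), via vicinal diol 43 (not isolated)
Conditions: OsO4 (cat.), NaIO4, 2,6-lutidine, dioxane/H2O, rt
Reagents that add atoms: osmium tetroxide (catalytic oxygen carrier), O=[Os](=O)(=O)=O; sodium periodate, [Na+].[O-]I(=O)(=O)=O
Why: Lemieux–Johnson cleavage, in which OsO4 dihydroxylates the electron-rich trisubstituted alkene in preference to the hindered electron-poor tetrasubstituted enone and periodate cleaves the diol.

Step 26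
Reactants: 44 C15 aldehyde
Product: 45 C15 carboxylic acid (acetonide, silyl ethers and enone intact)
Conditions: NaClO2, NaH2PO4, 2-methyl-2-butene, t-BuOH/H2O, rt
Reagents that add atoms: sodium chlorite, [Na+].[O-]Cl=O
Why: Pinnick oxidation converts the aldehyde into the acid under buffered conditions that leave the acetonide, the silyl ethers and the enone intact.

Step 27
Reactants: 45 C15 carboxylic acid
Product: 47 3β,6β-dihydroxy-7-oxo-9α,13-epoxy spirolactone (deacetyl target), via hydroxy lactone enone 46 (not isolated)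
Conditions: 48% aq. HF, MeCN, 0 °C → rt; then TsOH·H2O (cat.), CH2Cl2, rt
Reagents that add atoms: none
Why: Acid removes both silyl ethers and the acetonide, the freed C16 hydroxyl lactonises onto the C15 acid, and the tertiary C13 hydroxyl then adds to C9 of the enone (intramolecular oxa-Michael, 5-exo-trig), where axial attack anti to the C10 methyl group and the reversibility of the addition should place oxygen on the α-face of C9, protonation of the enol gives the equatorial 8α-methyl group, and C13 keeps the configuration brought in from malic acid.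

Step 28
Reactants: 47 3β,6β-diol spirolactone; 10 acetic anhydride
Product: 48 CNP0325396.1 (3β-acetoxy-6β-hydroxy-7-oxo-9α,13R-epoxy spirolactone with C15 lactone carbonyl)
Conditions: Ac2O (1.2 eq), pyridine, 0 °C → rt
Reagents that add atoms: acetic anhydride (10), CC(=O)OC(C)=O
Why: Acetylation should be selective for the equatorial 3β-hydroxyl because the axial 6β-hydroxyl is shielded by the methyl groups on C4 and C10 and by the neighbouring carbonyl.

**Compound list**
1 | δ-valerolactone | O=C1CCCCO1 | starting material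
2 | iodomethane | CI | starting material
3 | lithium enolate of δ-valerolactone | [Li+].[O-]C1=CCCCO1 | intermediate
4 | 3-methyltetrahydro-2H-pyran-2-one (racemic) | CC1CCCOC1=O | intermediate
5 | N,O-dimethylhydroxylamine hydrochloride | Cl.CNOC | starting material
6 | 5-hydroxy-N-methoxy-N,2-dimethylpentanamide (racemic) | CON(C)C(=O)C(C)CCCO | intermediate
7 | isopropenylmagnesium bromide | CC(=C)[Mg]Br | starting material
8 | 7-hydroxy-2,4-dimethylhept-1-en-3-one (racemic) | CC(=C)C(=O)C(C)CCCO | intermediate
9 | 4,6-dimethyl-5-oxohept-6-enoic acid (racemic) | CC(=C)C(=O)C(C)CCC(=O)O | intermediate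
10 | acetic anhydride | CC(=O)OC(C)=O | starting material
11 | 5-methyl-6-(prop-1-en-2-yl)-3,4-dihydro-2H-pyran-2-one | CC(=C)C1=C(C)CCC(=O)O1 | intermediate
12 | chloromagnesium Z-enolate of the ring-opened Weinreb amide | CON(C)C(=O)CC/C(C)=C(\O[Mg]Cl)C(C)=C | intermediate
13 | (Z)-5-(tert-butyldimethylsilyloxy)-N-methoxy-N,4,6-trimethylhepta-4,6-dienamide | CON(C)C(=O)CC/C(C)=C(\O[Si](C)(C)C(C)(C)C)C(C)=C | intermediate
14 | isobutyronitrile | CC(C)C#N | starting material
15 | lithium hemiaminal adduct of 13 and lithiated isobutyronitrile | CON(C)C(O[Li])(CC/C(C)=C(\O[Si](C)(C)C(C)(C)C)C(C)=C)C(C)(C)C#N | intermediate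
16 | (Z)-7-(tert-butyldimethylsilyloxy)-2,2,6,8-tetramethyl-3-oxonona-6,8-dienenitrile | N#CC(C)(C)C(=O)CC/C(C)=C(\O[Si](C)(C)C(C)(C)C)C(C)=C | intermediate
17 | (3S,6Z)-7-(tert-butyldimethylsilyloxy)-3-hydroxy-2,2,6,8-tetramethylnona-6,8-dienenitrile | N#CC(C)(C)[C@@H](O)CC/C(C)=C(\O[Si](C)(C)C(C)(C)C)C(C)=C | intermediate
18 | (3S,6Z)-3,7-bis(tert-butyldimethylsilyloxy)-2,2,6,8-tetramethylnona-6,8-dienenitrile | N#CC(C)(C)[C@@H](O[Si](C)(C)C(C)(C)C)CC/C(C)=C(\O[Si](C)(C)C(C)(C)C)C(C)=C | intermediate
19 | N-diisobutylalumino imine of 20 | CC(C)C[Al](CC(C)C)N=CC(C)(C)[C@@H](O[Si](C)(C)C(C)(C)C)CC/C(C)=C(\O[Si](C)(C)C(C)(C)C)C(C)=C | intermediate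
20 | (3S,6Z)-3,7-bis(tert-butyldimethylsilyloxy)-2,2,6,8-tetramethylnona-6,8-dienal | O=CC(C)(C)[C@@H](O[Si](C)(C)C(C)(C)C)CC/C(C)=C(\O[Si](C)(C)C(C)(C)C)C(C)=C | intermediate
21 | nitromethane | C[N+](=O)[O-] | starting material
22 | (4S,7Z)-4,8-bis(tert-butyldimethylsilyloxy)-3,3,7,9-tetramethyl-1-nitrodeca-7,9-dien-2-ol (C2 epimers) | [O-][N+](=O)CC(O)C(C)(C)[C@@H](O[Si](C)(C)C(C)(C)C)CC/C(C)=C(\O[Si](C)(C)C(C)(C)C)C(C)=C | intermediate
23 | (1E,4S,7Z)-4,8-bis(tert-butyldimethylsilyloxy)-3,3,7,9-tetramethyl-1-nitrodeca-1,7,9-triene | [O-][N+](=O)/C=C/C(C)(C)[C@@H](O[Si](C)(C)C(C)(C)C)CC/C(C)=C(\O[Si](C)(C)C(C)(C)C)C(C)=C | intermediate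
24 | trans-fused cycloadduct: 3β-OTBS, 6α-nitro, 10β-methyl, 5α-H, C8=C9 enol TBS ether | CC(C)(C)[Si](C)(C)O[C@H]1CC[C@@]2(C)[C@@H]([C@@H]([N+](=O)[O-])CC(C)=C2O[Si](C)(C)C(C)(C)C)C1(C)C | intermediate
25 | potassium C6 nitronate of 24 | CC(C)(C)[Si](C)(C)O[C@H]1CC[C@@]2(C)[C@@H](C(=[N+]([O-])[O-])CC(C)=C2O[Si](C)(C)C(C)(C)C)C1(C)C.[K+] | intermediate
26 | C6 ketone (enol silane retained) | CC(C)(C)[Si](C)(C)O[C@H]1CC[C@@]2(C)[C@@H](C(=O)CC(C)=C2O[Si](C)(C)C(C)(C)C)C1(C)C | intermediate
27 | 6β-alcohol | CC(C)(C)[Si](C)(C)O[C@H]1CC[C@@]2(C)[C@@H]([C@H](O)CC(C)=C2O[Si](C)(C)C(C)(C)C)C1(C)C | intermediate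
28 | 6β-OTES ether | CC(C)(C)[Si](C)(C)O[C@H]1CC[C@@]2(C)[C@@H]([C@H](O[Si](CC)(CC)CC)CC(C)=C2O[Si](C)(C)C(C)(C)C)C1(C)C | intermediate
29 | C7=C8 enone with C9 ketone (3β-OTBS, 6β-OTES) | CC(C)(C)[Si](C)(C)O[C@H]1CC[C@@]2(C)[C@@H]([C@H](O[Si](CC)(CC)CC)C=C(C)C2=O)C1(C)C | intermediate
30 | (S)-malic acid | OC(=O)C[C@H](O)C(=O)O | starting material
31 | pivalaldehyde | CC(C)(C)C=O | starting material
32 | 2-[(2S,4S)-2-tert-butyl-5-oxo-1,3-dioxolan-4-yl]acetic acid | OC(=O)C[C@@H]1O[C@H](C(C)(C)C)OC1=O | intermediate
33 | 1-bromo-3-methylbut-2-ene (prenyl bromide) | CC(C)=CCBr | starting material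
34 | dilithium enolate carboxylate of 32 | [Li+].[Li+].[O-]C(=O)CC1=C([O-])O[C@@H](C(C)(C)C)O1 | intermediate
35 | 2-[(2S,4S)-2-tert-butyl-4-(3-methylbut-2-enyl)-5-oxo-1,3-dioxolan-4-yl]acetic acid | OC(=O)C[C@]1(CC=C(C)C)O[C@H](C(C)(C)C)OC1=O | intermediate
36 | (S)-2-(3-methylbut-2-enyl)butane-1,2,4-triol | OCC[C@](O)(CO)CC=C(C)C | intermediate
37 | 2-[(S)-2,2-dimethyl-4-(3-methylbut-2-enyl)-1,3-dioxolan-4-yl]ethanol | OCC[C@@]1(CC=C(C)C)COC(C)(C)O1 | intermediate
38 | (S)-4-(2-iodoethyl)-2,2-dimethyl-4-(3-methylbut-2-enyl)-1,3-dioxolane | ICC[C@@]1(CC=C(C)C)COC(C)(C)O1 | intermediate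
39 | alkyllithium from 38 | [Li]CC[C@@]1(CC=C(C)C)COC(C)(C)O1 | intermediate
40 | alkylcerium dichloride from 39 | Cl[Ce](Cl)CC[C@@]1(CC=C(C)C)COC(C)(C)O1 | intermediate
41 | C9 tertiary allylic alcohol with side chain (C9 configuration not assigned) | CC(C)(C)[Si](C)(C)O[C@H]1CC[C@@]2(C)[C@@H]([C@H](O[Si](CC)(CC)CC)C=C(C)C2(O)CC[C@@]3(CC=C(C)C)COC(C)(C)O3)C1(C)C | intermediate
42 | C8=C9 enone with C7 ketone and side chain | CC(C)(C)[Si](C)(C)O[C@H]1CC[C@@]2(C)[C@@H]([C@H](O[Si](CC)(CC)CC)C(=O)C(C)=C2CC[C@@]3(CC=C(C)C)COC(C)(C)O3)C1(C)C | intermediate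
43 | vicinal diol from the prenyl alkene of 42 (carbinol epimers) | CC(C)(C)[Si](C)(C)O[C@H]1CC[C@@]2(C)[C@@H]([C@H](O[Si](CC)(CC)CC)C(=O)C(C)=C2CC[C@@]3(CC(O)C(C)(C)O)COC(C)(C)O3)C1(C)C | intermediate
44 | C15 aldehyde | CC(C)(C)[Si](C)(C)O[C@H]1CC[C@@]2(C)[C@@H]([C@H](O[Si](CC)(CC)CC)C(=O)C(C)=C2CC[C@@]3(CC=O)COC(C)(C)O3)C1(C)C | intermediate
45 | C15 carboxylic acid | CC(C)(C)[Si](C)(C)O[C@H]1CC[C@@]2(C)[C@@H]([C@H](O[Si](CC)(CC)CC)C(=O)C(C)=C2CC[C@@]3(CC(=O)O)COC(C)(C)O3)C1(C)C | intermediate
46 | 3β,6β-dihydroxy C8=C9 enone with 13-hydroxy γ-lactone side chain | O[C@H]1CC[C@@]2(C)[C@@H]([C@H](O)C(=O)C(C)=C2CC[C@]3(O)COC(=O)C3)C1(C)C | intermediate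
47 | 3β,6β-dihydroxy-7-oxo-9α,13-epoxy spirolactone (deacetyl target) | O[C@H]1CC[C@@]2(C)[C@@H]([C@H](O)C(=O)[C@@H](C)[C@]23CC[C@@]2(COC(=O)C2)O3)C1(C)C | intermediate
48 | CNP0325396.1 | CC(=O)O[C@H]1CC[C@@]2(C)[C@@H]([C@H](O)C(=O)[C@@H](C)[C@]23CC[C@@]2(COC(=O)C2)O3)C1(C)C | target

**Step count**
Total: 28 steps. Longest linear sequence: 23 steps (steps 1–17 and 23–28); the side chain takes 5 steps (18–22).

**Steps most likely to fail**

Step 13 (carries the label). Bond formation at the fully substituted C10 may be slower than thermal 1,5-hydrogen shift in the diene or loss of the enol silyl group, and facial control between C10 and C3 may be weak. The fallback sets out from 23 and returns at 24, and makes the same two bonds stepwise by known anionic chemistry. Bu4N[Ph3SiF2] in THF at −78 → 0 °C should cleave the enol silyl ether faster than the secondary alkyl silyl ether and release the tetrasubstituted enolate, whose Michael addition to the nitroalkene closes ring A. Protonation gives the ring A nitro enone F1. Where the nitronate has not already added to the isopropenyl ketone, DBU in MeCN should close ring B by the second Michael addition to the bicyclic nitro ketone F2. Silylation of F2 with TBSOTf/Et3N (C9 can enolise only toward C8; any silyl nitronate is hydrolysed on aqueous work-up) gives 24.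

Step 14. Deprotonation and oxygen transfer at the hindered C6 may be slow, and the enol silane may be lost during the basic, oxidative treatment. The fallback sets out from 24 and returns at 26, and is reductive instead of oxidative. SnCl2/PhSH/Et3N in MeCN should reduce the secondary nitro group to the C6 oxime F3 under near-neutral conditions. Buffered aqueous TiCl3/NH4OAc in THF (pH about 6) then cleaves the N–O bond and hydrolyses the imine to ketone 26.

Step 27. Several events share one flask: the primary C16 hydroxyl may add to C9 before it lactonises (giving a six-membered ether), the conjugate addition at the hindered C9 may stall, and the axial C6 carbinol may epimerise by enolisation in the meantime. The fallback sets out from 44 and returns at 47; it changes the order of ring closure and ties up O16 at the aldehyde oxidation level before C9 is attacked. PPTS in MeOH at 0 °C should cleave the acetonide of 44 and trap the C15 aldehyde with the C16 hydroxyl as the enone methyl lactol acetal F4, in which the tertiary C13 hydroxyl is the only free hydroxyl. Camphorsulfonic acid in CH2Cl2 then effects the conjugate addition to the spiro tetrahydrofuran acetal F5. mCPBA with BF3·OEt2 oxidises the cyclic acetal to the silyl-protected spirolactone F6, and aqueous HF in MeCN removes both silyl groups to give 47.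

Further compounds
F1 | step 13 | ring A nitro enone (C10: methyl and 2-methylacryloyl; C5: nitromethyl; 3β-OTBS) | CC(C)(C)[Si](C)(C)O[C@H]1CC[C@](C)(C(=O)C(C)=C)[C@@H](C[N+](=O)[O-])C1(C)C
F2 | step 13 | bicyclic nitro ketone (9-oxo; 8α-methyl; 6α-nitro; 3β-OTBS) | CC(C)(C)[Si](C)(C)O[C@H]1CC[C@@]2(C)[C@@H]([C@@H]([N+](=O)[O-])C[C@@H](C)C2=O)C1(C)C
F3 | step 14 | C6 oxime of the cycloadduct | CC(C)(C)[Si](C)(C)O[C@H]1CC[C@@]2(C)[C@@H](C(=NO)CC(C)=C2O[Si](C)(C)C(C)(C)C)C1(C)C
F4 | step 27 | enone methyl lactol acetal with free C13 hydroxyl (3β-OTBS; 6β-OTES) | CC(C)(C)[Si](C)(C)O[C@H]1CC[C@@]2(C)[C@@H]([C@H](O[Si](CC)(CC)CC)C(=O)C(C)=C2CC[C@]3(O)COC(OC)C3)C1(C)C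
F5 | step 27 | spiro tetrahydrofuran methyl lactol acetal (3β-OTBS; 6β-OTES) | CC(C)(C)[Si](C)(C)O[C@H]1CC[C@@]2(C)[C@@H]([C@H](O[Si](CC)(CC)CC)C(=O)[C@@H](C)[C@]23CC[C@@]2(COC(OC)C2)O3)C1(C)C
F6 | step 27 | 3-O-TBS-6-O-TES spirolactone | CC(C)(C)[Si](C)(C)O[C@H]1CC[C@@]2(C)[C@@H]([C@H](O[Si](CC)(CC)CC)C(=O)[C@@H](C)[C@]23CC[C@@]2(COC(=O)C2)O3)C1(C)C
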